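## Analysis of the target

Target 33 is a cis-fused bicyclo[5.3.0]dec-8-ene of the daucane type, in which a cyclopentane (C1–C5) shares the C1–C5 bond with a cycloheptene (C1, C5, C6, C7, C8, C9, C10) that holds the trisubstituted C8=C9 bond. The atoms are numbered here C1 (quaternary, methyl), C2 (CHOH), C3 (CH2), C4 (tertiary carbinol with isopropyl), C5 (ring-fusion CH), C6 (CH–O-angeloyl), C7 (CH2), C8 (methyl-bearing alkene carbon), C9 (=CH) and C10 (CH–O-angeloyl). In this numbering the six stereocentres are 1R, 2R, 4S, 5R, 6R and 10R. The C1 methyl group, H5, the C2 hydroxyl, the isopropyl group and the C6 oxygen lie on one face of the bicycle, and the C4 hydroxyl and the C10 oxygen on the other, so the pairs C2–O/C10–O and C4–O/C6–O are both 1,3-anti. The sensitive groups are the two angelates (Z-2-methylbut-2-enoates, which isomerise to tiglates under nucleophilic catalysis, strong base or heat and can migrate to the free C2 hydroxyl), the allylic C10 ester and the tertiary C4 alcohol. The hard part is the crowded run C4–C5–C1, where a tertiary carbinol and a quaternary carbon flank the ring-fusion methine, together with oxygen on four ring carbons in a fixed relative arrangement. The strategy rests on one feature: C4 is joined to C5 through C3, C2 and the quaternary C1, so a carbenoid at C5 is 1,5 to the C4–H bond of an open-chain precursor in which C4 is an ordinary secondary silyl ether. Insertion closes the cyclopentane C1–C5 and turns that secondary carbinol carbon into the tertiary one with its configuration kept, and because C1 has no hydrogen the carbenoid cannot escape by a 1,2-hydride shift.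

## Retrosynthetic reasoning

**Esters and silyl groups (33 ← 32 ← 29 + 30).** The two O–Si bonds are cut last and the two ester C–O bonds just before. The angelates are the most fragile groups, so they come from angelic acid 30 only after all basic, reductive and organometallic steps are over. One molecule of 30 is needed for each of the two hydroxyls. The forward steps must acylate two hindered secondary alcohols without Z to E isomerisation and then free C2–OH and C4–OH without acyl migration.

**Seven-membered ring (29 ← 28).** The cycloheptene is opened at C8=C9, which leads to a methallyl group on C6 and a vinyl group on C10. A closure at C9–C10 from a vinyl iodide and an aldehyde was considered. It would need the C7–C8–C9 unit delivered to C6 as a 3-iodo-2-methylallyl metal, and such reagents add through the iodine-bearing carbon, so the wrong constitution would result. Metathesis needs only two simple alkenes and fixes the position of the double bond.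

**C9–C10 bond (28 ← 25 + 26).** The vinyl group is cut from C10, which gives the lactol 25 (a masked C10 aldehyde with C6–O) and the vinyl Grignard reagent 26. The forward addition has to set C10 (R); a magnesium chelate between the C6 alkoxide and the C10 carbonyl is counted on for that.

**C6–C7 bond and differentiation of the two carbonyls (25 ← 24 ← 20 + 21).** The methallyl group is cut from C6. In the forward sense the new C6 alcohol closes onto the cis C10 ester, and the γ-lactone 24 both protects C6–O and marks C10 for reduction to the lactol. C6 (R) is set by reagent control, because the aldehyde 20 is flanked by two fully substituted carbons and its own facial bias cannot be predicted.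

**C6 oxidation level (20 ← 19).** The aldehyde comes from the diester 19 by reduction of the less hindered ester, the one on the tertiary C5 and not the one on the quaternary C1.

**C4–C5 bond, the key disconnection (19 ← 17).** The cyclopentane is opened between the tertiary carbinol carbon and the ring-fusion carbon. This is the only ring bond whose cleavage leaves an acyclic chain with all three remaining stereocentres (C1, C2, C4) accessible by standard asymmetric reactions. The forward reaction must insert a C5 carbenoid into the C4–H bond with retention and with the C6 ester trans to isopropyl.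

**Diazo group and C5–C6 ester (17 ← 14 ← 12).** The diazo group is traced to the CH2 of a succinate, whose only acidic position is C5. The CH2CO2Me arm is traced to an allyl group, which survives the preceding strongly basic step and is cleaved to the ester in one operation.

**C1–allyl bond (12 ← 11 ← 8 + 9).** The quaternary centre is cut at its bond to the allyl group, which gives the β-hydroxy ester 8 and allyl bromide 9. Alkylation of the chelated dianion places the allyl group anti to the C2 hydroxyl, and that is the relationship C1/C2 needs. The C2 alcohol is silylated only afterwards.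

**C1–C2 bond (8 ← 7 ← 4 + 5).** An aldol disconnection gives the aldehyde 4 and the propionyl oxazolidinone 5. Only the carbinol centre C2 has to be right, since the methyl-bearing centre is erased in the next enolate. The auxiliary is used because the β-silyloxy stereocentre of 4 cannot be relied on to give the 1,3-syn relationship of C2 and C4.

**C4 stereocentre (4 ← 3 ← 2 ← 1).** The C4 carbinol comes from the β-keto ester 1 by asymmetric hydrogenation. This single catalytic step sets the centre that the key step later carries into the ring.

## Alternatives that were turned down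

Alternative 1: ring contraction–expansion of a decalin.
- Disconnection: the C1–C5 bond of the hydroazulene is traced back to a C1–C6 bond of a decalin, so the 5/7 system is made from a 6/6 system by a 1,2-shift.
- Forward key step: a tertiary alkoxide at C6, formed with KOtBu, pushes C1 from C6 onto C5 while an equatorial methanesulfonate leaves from C5. C1–C5 forms, C1–C6 breaks, and the cis-fused hydroazulen-6-one A1 results with C8=C9 already in place.
- In favour: decalins are easy to build and control. The shift is stereospecific (antiperiplanar migration, inversion at C5, retention in the migrating C1), so the ring fusion is secure. The seven-membered ring, the C6 oxygen and the alkene are all present right after the key step.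
- Against, for this target:
  - A1 carries C4 only as a secondary silyl ether without the isopropyl group. The tertiary carbinol would have to be made late, by oxidation to a cyclopentanone and addition of an isopropyl nucleophile such as iPrMgCl next to the ring fusion. That ketone can enolise toward C5, can eliminate the C2 silyloxy group, and is prone to being reduced or enolised instead of attacked.
  - The C6 ketone of A1 is β,γ-unsaturated and can slip into conjugation under the basic conditions of its own formation.
  - Its reduction must place oxygen on the convex face, against the normal approach of hydride.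
  - Six correctly related stereocentres have to be assembled on the decalin before the key step.
- Comparison: Alternative 1 is stronger on the seven-membered ring (closed in the key step, where the chosen route spends five further steps) and on the certainty of the ring fusion. The chosen strategy offers instead the complete C4 centre (oxygen, isopropyl and configuration) from a catalytic hydrogenation and a stereospecific insertion, a nine-step approach to its key step, and no late addition to a hindered, enolisable ketone.

Alternative 2: [4+3] union by cyclopropanation and Cope rearrangement.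
- Disconnection: C7–C8 and C1–C10, joining a three-carbon vinylcarbenoid unit (C8–C9–C10) with a diene (C7=C6–C5=C1) carried on the five-membered ring.
- Forward key step: Rh2(S-DOSP)4, a chiral carboxylate of divalent rhodium, generates the vinylcarbenoid, which cyclopropanates C6=C7. The cis-divinylcyclopropane rearranges through a boat transition state to the cycloheptadiene A2.
- In favour: the route is convergent. The seven-membered ring, the quaternary C1 and C10 arise in one catalytic step under catalyst control, and the Cope step is stereospecific.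
- Against, for this target:
  - The Cope terminus C1 is a fully substituted alkene carbon inside a ring that already carries the C2 and C4 stereocentres, so the rearrangement is slowed and the catalyst meets a chiral partner.
  - A2 has the wrong functionality at four positions: an ester at C8 that must become a methyl group; no oxygen at C4, so a tertiary C–H would have to be hydroxylated late with nothing to direct it; a C5=C6 enol ether whose hydrolysis must deliver the cis-fusion hydrogen at C5; and a C6 ketone whose reduction must again put oxygen on the convex face.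
- Comparison: Alternative 2 is clearly stronger on convergence and on step count to the bicyclic skeleton. The chosen strategy offers the correct oxidation pattern from the start (C4 oxygen, C8 methyl), a C5 centre formed directly as a saturated carbon, and no late oxidation of an unactivated tertiary C–H bond.

Alternative 3: glycol cleavage of a photoadduct.
- Disconnection: the C6 and C10 carbonyl groups are reconnected as a C6–C10 bond. The seven-membered ring is then stored as a cyclobutane (C1, C5, C6, C10) fused to a five-membered ring (C6–C10), the outcome of a [2+2] photocycloaddition.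
- Forward key step: Pb(OAc)4 (tetravalent lead) breaks the C6–C10 bond, which carries a cis-diol, and merges the four- and five-membered rings into the seven-membered ring of the dione A3.
- In favour: the photocycloaddition sets the cis relationship of C1 and C5 and builds the quaternary C1. The cleavage is normally clean, both ring oxygens at C6 and C10 arrive together, and A3 already has the complete C4 carbinol.
- Against, for this target:
  - A3 is a β-hydroxy ketone (C4–OH/C6=O) with a free tertiary hydroxyl, open to retro-aldol opening of the cyclopentane and to epimerisation at C5.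
  - C8 is a saturated methine, so C8=C9 must be introduced by dehydrogenation that chooses C9 over C7 between two ketones.
  - Both ketones must then be reduced with opposite facial outcomes (C6 oxygen convex, C10 oxygen concave) in the same molecule.
  - The facial course of the photocycloaddition relative to C2 and C4 is not secured.
- Comparison: Alternative 3 is as strong as or stronger than the chosen route in forming the seven-membered ring and placing both ring oxygens in one step, and equal in having C4 complete. The chosen strategy offers carbinols at C6 and C10 made one at a time by additions under reagent and chelate control without passing through the dione, a C8=C9 bond whose position is fixed by metathesis, and a C4 centre set by transfer instead of by the facial course of a photoreaction.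

Key step: step 10

Assumption: the B-methallyl borane made from (+)-Ipc2BOMe (the (−)-α-pinene series) is taken to attack the Re face of an aldehyde, the facial sense known for its allyl analogue.

## Route

Step 1
Reactants: 1 methyl 4-methyl-3-oxopentanoate
Product: 2 methyl (3S)-3-hydroxy-4-methylpentanoate
Conditions: H2 (50 atm), RuCl2[(R)-BINAP] (0.2 mol %), MeOH, 50 °C
Reagents that add atoms: none
Why: Noyori asymmetric hydrogenation of a β-keto ester; the (R)-BINAP complex of divalent ruthenium binds the keto ester as a chelate and delivers hydrogen to the face that gives the 3S carbinol (S because isopropyl outranks CH2CO2Me). This centre becomes C4 of the target.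

Step 2
Reactants: 2 methyl (3S)-3-hydroxy-4-methylpentanoate
Product: 3 methyl (3S)-4-methyl-3-[(triethylsilyl)oxy]pentanoate
Conditions: Et3SiCl, imidazole, DMF, 0 °C → rt
Reagents that add atoms: chlorotriethylsilane, CC[Si](Cl)(CC)CC
Why: Silylation of a secondary alcohol. The triethylsilyl ether is chosen because it later activates the C4–H bond toward the carbenoid, is small enough not to block it, and can still be removed from a tertiary oxygen at the end.

Step 3
Reactants: 3 methyl (3S)-4-methyl-3-[(triethylsilyl)oxy]pentanoate
Product: 4 (3S)-4-methyl-3-[(triethylsilyl)oxy]pentanal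
Conditions: iBu2AlH (1.05 equiv), CH2Cl2, −78 °C; MeOH, then aq. potassium sodium tartrate
Reagents that add atoms: none
Why: Half-reduction of a β-silyloxy ester. The aluminium hemiacetal is stable at −78 °C and gives the aldehyde only on work-up, and the stereocentre is not touched.

Step 4
Reactants: 5 (4S)-4-benzyl-3-propanoyl-1,3-oxazolidin-2-one, 4 (3S)-4-methyl-3-[(triethylsilyl)oxy]pentanal
Product: 7 (4S)-4-benzyl-3-{(2S,3R,5S)-3-hydroxy-2,6-dimethyl-5-[(triethylsilyl)oxy]heptanoyl}-1,3-oxazolidin-2-one, via dibutylboron Z-enolate 6 (not isolated)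
Conditions: 5, Bu2BOTf, iPr2NEt, CH2Cl2, −78 → 0 °C; then 4, −78 → 0 °C; pH 7 buffer, MeOH, H2O2
Reagents that add atoms: none
Why: Evans syn-aldol reaction. The Z boron enolate reacts through a Zimmerman–Traxler chair in which the benzyl group of the auxiliary screens one enolate face, which sets the 3R carbinol (C2 of the target, 1,3-syn to C4) regardless of the weak bias of the β-silyloxy centre. The 2S methyl centre formed with it is erased in step 6.

Step 5
Reactants: 7 (4S)-4-benzyl-3-{(2S,3R,5S)-3-hydroxy-2,6-dimethyl-5-[(triethylsilyl)oxy]heptanoyl}-1,3-oxazolidin-2-one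
Product: 8 methyl (2S,3R,5S)-3-hydroxy-2,6-dimethyl-5-[(triethylsilyl)oxy]heptanoate
Conditions: MeMgBr (1.2 equiv), MeOH, CH2Cl2, 0 °C
Reagents that add atoms: methanol, CO
Why: Transesterification of the imide with bromomagnesium methoxide. The exocyclic carbonyl is attacked selectively and the conditions are mild enough to avoid retro-aldol cleavage and loss of the triethylsilyl ether.

Step 6
Reactants: 8 methyl (2S,3R,5S)-3-hydroxy-2,6-dimethyl-5-[(triethylsilyl)oxy]heptanoate, 9 3-bromoprop-1-ene
Product: 11 methyl (2R,3R,5S)-3-hydroxy-2,6-dimethyl-2-(prop-2-en-1-yl)-5-[(triethylsilyl)oxy]heptanoate, via dilithium alkoxide enolate 10 (not isolated)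
Conditions: LiN(iPr)2 (2.3 equiv), THF, −78 → −20 °C; then 9, DMPU, −78 → 0 °C; aq. NH4Cl
Reagents that add atoms: none
Why: Fráter–Seebach alkylation. In the lithium-chelated dianion the enolate face syn to the C3 chain is blocked, so allyl bromide enters anti to the alkoxide and the quaternary centre (C1 of the target) forms with allyl anti and methyl syn to the C2 oxygen.

Step 7
Reactants: 11 methyl (2R,3R,5S)-3-hydroxy-2,6-dimethyl-2-(prop-2-en-1-yl)-5-[(triethylsilyl)oxy]heptanoate
Product: 12 methyl (2R,3R,5S)-3-[(tert-butyldimethylsilyl)oxy]-2,6-dimethyl-2-(prop-2-en-1-yl)-5-[(triethylsilyl)oxy]heptanoate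
Conditions: tBuMe2SiOTf, 2,6-lutidine, CH2Cl2, −78 → 0 °C
Reagents that add atoms: tert-butyldimethylsilyl trifluoromethanesulfonate, CC(C)(C)[Si](C)(C)OS(=O)(=O)C(F)(F)F
Why: Silylation of a hindered secondary alcohol with a silyl triflate. The C2 oxygen must be capped before an ester is made at C6, since a free C2 alkoxide would close a γ-lactone onto it, and the robust silyl group lasts to the final step.

Step 8
Reactants: 12 methyl (2R,3R,5S)-3-[(tert-butyldimethylsilyl)oxy]-2,6-dimethyl-2-(prop-2-en-1-yl)-5-[(triethylsilyl)oxy]heptanoate
Product: 14 dimethyl (2R)-2-{(1R,3S)-1-[(tert-butyldimethylsilyl)oxy]-4-methyl-3-[(triethylsilyl)oxy]pentyl}-2-methylbutanedioate, via aldehyde 13 (not isolated)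
Conditions: O3, 2.5 M NaOH in MeOH, CH2Cl2, −78 °C
Reagents that add atoms: ozone, [O-][O+]=O; methanol, CO
Why: Ozonolysis in methanolic NaOH. The aldehyde formed from the terminal alkene is trapped as its methyl hemiacetal and oxidised by ozone to the methyl ester in the same flask. No stereocentre is α to a carbonyl that could enolise, and both silyl ethers tolerate the cold base.

Step 9
Reactants: 14 dimethyl (2R)-2-{(1R,3S)-1-[(tert-butyldimethylsilyl)oxy]-4-methyl-3-[(triethylsilyl)oxy]pentyl}-2-methylbutanedioate
Product: 17 dimethyl (2R)-2-{(1R,3S)-1-[(tert-butyldimethylsilyl)oxy]-4-methyl-3-[(triethylsilyl)oxy]pentyl}-3-diazo-2-methylbutanedioate, via lithium enolate 15 (not isolated), via trifluoroacetyl diester 16 (not isolated)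
Conditions: LiN(SiMe3)2, THF, −78 °C; CF3CO2CH2CF3; aq. NH4Cl; then 4-acetamidobenzenesulfonyl azide, Et3N, H2O, MeCN, rt
Reagents that add atoms: 4-acetamidobenzenesulfonyl azide, CC(=O)Nc1ccc(cc1)S(=O)(=O)N=[N+]=[N-]
Why: Deacylative (detrifluoroacetylative) diazo transfer. C5 is the only enolisable position because C1 is quaternary; Claisen-type trifluoroacetylation activates it, and the sulfonyl azide then transfers N2 with loss of the trifluoroacetyl group.

Step 10
Reactants: 17 dimethyl (2R)-2-{(1R,3S)-1-[(tert-butyldimethylsilyl)oxy]-4-methyl-3-[(triethylsilyl)oxy]pentyl}-3-diazo-2-methylbutanedioate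
Product: 19 dimethyl (1R,2S,3S,5R)-5-[(tert-butyldimethylsilyl)oxy]-1-methyl-3-(propan-2-yl)-3-[(triethylsilyl)oxy]cyclopentane-1,2-dicarboxylate, via rhodium carbenoid 18 (not isolated)
Conditions: Rh2(OAc)4 (1 mol %), CH2Cl2, 40 °C, slow addition of 17
Reagents that add atoms: none
Why: Rh2(OAc)4 (divalent rhodium) expels N2 from 17 and gives the electrophilic carbenoid 18 at C5, which inserts into the C4–H bond in a concerted three-centre event with hydride-transfer character. The closest known reaction type is the dirhodium-catalysed intramolecular 1,5 C–H insertion of α-diazo esters into ether-activated C–H bonds, which runs with retention at the carbon attacked. The cyclopentane C1–C2–C3–C4–C5 closes through a chair-like six-centre array (C5, C1, C2, C3, C4 and the migrating hydrogen), the 1,5 mode, which is favoured over 1,4 and 1,6 insertion. C4 is not created but transferred: the new C–C bond forms on the face from which hydrogen leaves, so the S secondary silyl ether of step 1 becomes the tertiary carbinol with isopropyl on the methyl face and oxygen on the opposite face. C5 is new, and its C6 ester should take the side trans to the isopropyl group and to the C1 methyl group, next to the C10 ester and the silyloxy group, both in the chair-like transition state and at equilibrium. The step needs site selectivity against the C2–H, C3–H, isopropyl and silyl C–H bonds; it rests on the five-membered-ring preference, on activation of C4–H by the oxygen lone pairs and on its tertiary character. C1 is quaternary, so the 1,2-hydride shift that normally destroys α-alkyl carbenoids has no hydrogen to use.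

Step 11
Reactants: 19 dimethyl (1R,2S,3S,5R)-5-[(tert-butyldimethylsilyl)oxy]-1-methyl-3-(propan-2-yl)-3-[(triethylsilyl)oxy]cyclopentane-1,2-dicarboxylate
Product: 20 methyl (1R,2S,3S,5R)-5-[(tert-butyldimethylsilyl)oxy]-2-formyl-1-methyl-3-(propan-2-yl)-3-[(triethylsilyl)oxy]cyclopentane-1-carboxylate
Conditions: iBu2AlH (1.2 equiv), toluene, −78 °C; MeOH, then aq. potassium sodium tartrate
Reagents that add atoms: none
Why: Chemoselective half-reduction of an ester. The C6 ester sits on the tertiary C5 and is attacked before the C10 ester on the quaternary C1, and the crowded aluminium hemiacetal persists at −78 °C until the quench. The work-up is kept neutral so that the β-silyloxy aldehyde neither epimerises at C5 nor eliminates.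

Step 12
Reactants: 20 methyl (1R,2S,3S,5R)-5-[(tert-butyldimethylsilyl)oxy]-2-formyl-1-methyl-3-(propan-2-yl)-3-[(triethylsilyl)oxy]cyclopentane-1-carboxylate, 21 (2-methylprop-2-en-1-yl)magnesium chloride
Product: 24 (3R,3aR,4S,6R,6aR)-6-[(tert-butyldimethylsilyl)oxy]-6a-methyl-3-(2-methylprop-2-en-1-yl)-4-(propan-2-yl)-4-[(triethylsilyl)oxy]hexahydro-1H-cyclopenta[c]furan-1-one, via B-methallyldiisopinocampheylborane 22 (not isolated), via hydroxy ester 23 (not isolated)
Conditions: 21, (+)-Ipc2BOMe, Et2O, −78 °C → rt; then 20, −78 °C → rt; NaOH, H2O2; then K2CO3, MeOH, rt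
Reagents that add atoms: none
Why: Brown asymmetric methallylboration under reagent control. The borane of the (−)-α-pinene series adds through a chair transition state to the Re face of the aldehyde and sets C6 as R. The new alcohol then closes onto the cis C10 ester to the γ-lactone, which protects C6–O and singles out C10 for the next reduction.

Step 13
Reactants: 24 (3R,3aR,4S,6R,6aR)-6-[(tert-butyldimethylsilyl)oxy]-6a-methyl-3-(2-methylprop-2-en-1-yl)-4-(propan-2-yl)-4-[(triethylsilyl)oxy]hexahydro-1H-cyclopenta[c]furan-1-one
Product: 25 (3R,3aR,4S,6R,6aR)-6-[(tert-butyldimethylsilyl)oxy]-6a-methyl-3-(2-methylprop-2-en-1-yl)-4-(propan-2-yl)-4-[(triethylsilyl)oxy]hexahydro-1H-cyclopenta[c]furan-1-ol (both epimers at the lactol carbon)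
Conditions: iBu2AlH, CH2Cl2, −78 °C; aq. potassium sodium tartrate
Reagents that add atoms: none
Why: Reduction of a γ-lactone to the lactol. The aluminium lactolate next to the quaternary C1 does not open at −78 °C, so reduction stops at the aldehyde oxidation level of C10.

Step 14
Reactants: 25 (3R,3aR,4S,6R,6aR)-6-[(tert-butyldimethylsilyl)oxy]-6a-methyl-3-(2-methylprop-2-en-1-yl)-4-(propan-2-yl)-4-[(triethylsilyl)oxy]hexahydro-1H-cyclopenta[c]furan-1-ol, 26 ethenylmagnesium bromide
Product: 28 (1R)-1-{(1S,2R,3S,5R)-5-[(tert-butyldimethylsilyl)oxy]-2-[(1R)-1-hydroxy-3-methylbut-3-en-1-yl]-1-methyl-3-(propan-2-yl)-3-[(triethylsilyl)oxy]cyclopentyl}prop-2-en-1-ol, via open hydroxy aldehyde magnesium alkoxide 27 (not isolated)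
Conditions: 26 (5 equiv), THF, 0 °C → rt
Reagents that add atoms: none
Why: Grignard addition to the open hydroxy aldehyde form of a lactol. The magnesium alkoxide at C6–O holds the C10 carbonyl oxygen on the C5 side (Cram chelate), the face toward the C1–C2 bond is then closed, and vinyl should enter from the outer face past the C1 methyl group. That gives the 10R carbinol, anti to the C2 oxygen.

Step 15
Reactants: 28 (1R)-1-{(1S,2R,3S,5R)-5-[(tert-butyldimethylsilyl)oxy]-2-[(1R)-1-hydroxy-3-methylbut-3-en-1-yl]-1-methyl-3-(propan-2-yl)-3-[(triethylsilyl)oxy]cyclopentyl}prop-2-en-1-ol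
Product: 29 (1S,2R,4S,5R,6R,10R)-2-[(tert-butyldimethylsilyl)oxy]-1,8-dimethyl-4-(propan-2-yl)-4-[(triethylsilyl)oxy]bicyclo[5.3.0]dec-8-ene-6,10-diol (target numbering)
Conditions: second-generation Grubbs catalyst (H2IMes)(PCy3)Cl2Ru=CHPh (5 mol %), CH2Cl2, 40 °C
Reagents that add atoms: none
Why: Ring-closing metathesis. The catalyst loads on the vinyl group, helped by the free allylic hydroxyl, and closes onto the 1,1-disubstituted methallyl alkene; the two arms are cis on the cyclopentane, so the seven-membered ring forms with C8=C9 fixed in position and necessarily Z.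

Step 16
Reactants: 29 (1S,2R,4S,5R,6R,10R)-2-[(tert-butyldimethylsilyl)oxy]-1,8-dimethyl-4-(propan-2-yl)-4-[(triethylsilyl)oxy]bicyclo[5.3.0]dec-8-ene-6,10-diol, 30 angelic acid
Product: 32 (1S,2R,4S,5R,6R,10R)-2-[(tert-butyldimethylsilyl)oxy]-1,8-dimethyl-4-(propan-2-yl)-4-[(triethylsilyl)oxy]bicyclo[5.3.0]dec-8-ene-6,10-diyl bis[(2Z)-2-methylbut-2-enoate] (target numbering), via mixed anhydride 31 (not isolated)
Conditions: 30 (5 equiv), 2,4,6-Cl3C6H2COCl (5 equiv), Et3N (10 equiv), toluene, rt; then 29, 80 °C
Reagents that add atoms: angelic acid (second equivalent of 30), C/C=C(/C)C(=O)O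
Why: Yamaguchi-type esterification through the mixed anhydride 31, run without a nucleophilic pyridine catalyst because conjugate addition of such a catalyst is what turns angelates into tiglates. Each hydroxyl takes up one angeloyl group at the less hindered carbonyl of 31, so two molecules of angelic acid are built into 32, and the anhydride is used in excess so that the hindered C10 alcohol is esterified as well. Both carbinol configurations are retained because only O–acyl bonds form.

Step 17
Reactants: 32 (1S,2R,4S,5R,6R,10R)-2-[(tert-butyldimethylsilyl)oxy]-1,8-dimethyl-4-(propan-2-yl)-4-[(triethylsilyl)oxy]bicyclo[5.3.0]dec-8-ene-6,10-diyl bis[(2Z)-2-methylbut-2-enoate]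
Product: 33 (1R,2R,4S,5R,6R,10R)-2,4-dihydroxy-1,8-dimethyl-4-(propan-2-yl)bicyclo[5.3.0]dec-8-ene-6,10-diyl bis[(2Z)-2-methylbut-2-enoate] (target numbering)
Conditions: HF·pyridine, pyridine, THF, 0 °C → rt
Reagents that add atoms: none
Why: Fluoride-mediated cleavage of both silyl ethers in a buffered, weakly acidic medium. This avoids the basic conditions under which an angeloyl group could migrate to the C2 hydroxyl or isomerise, and no stereocentre is touched.

## Compound list

1 | methyl 4-methyl-3-oxopentanoate | COC(=O)CC(=O)C(C)C | starting material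
2 | methyl (3S)-3-hydroxy-4-methylpentanoate | COC(=O)C[C@H](O)C(C)C | intermediate
3 | methyl (3S)-4-methyl-3-[(triethylsilyl)oxy]pentanoate | COC(=O)C[C@H](O[Si](CC)(CC)CC)C(C)C | intermediate
4 | (3S)-4-methyl-3-[(triethylsilyl)oxy]pentanal | O=CC[C@H](O[Si](CC)(CC)CC)C(C)C | intermediate
5 | (4S)-4-benzyl-3-propanoyl-1,3-oxazolidin-2-one | CCC(=O)N1[C@@H](Cc2ccccc2)COC1=O | starting material
6 | dibutylboron Z-enolate of 5 | C/C=C(\OB(CCCC)CCCC)N1[C@@H](Cc2ccccc2)COC1=O | intermediate (not isolated)
7 | (4S)-4-benzyl-3-{(2S,3R,5S)-3-hydroxy-2,6-dimethyl-5-[(triethylsilyl)oxy]heptanoyl}-1,3-oxazolidin-2-one | O=C1OC[C@H](Cc2ccccc2)N1C(=O)[C@@H](C)[C@H](O)C[C@H](O[Si](CC)(CC)CC)C(C)C | intermediate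
8 | methyl (2S,3R,5S)-3-hydroxy-2,6-dimethyl-5-[(triethylsilyl)oxy]heptanoate | COC(=O)[C@@H](C)[C@H](O)C[C@H](O[Si](CC)(CC)CC)C(C)C | intermediate
9 | 3-bromoprop-1-ene | C=CCBr | starting material
10 | dilithium alkoxide enolate of 8 (lithium chelated between the two oxygens) | CO/C(O[Li])=C(\C)[C@H](O[Li])C[C@H](O[Si](CC)(CC)CC)C(C)C | intermediate (not isolated)
11 | methyl (2R,3R,5S)-3-hydroxy-2,6-dimethyl-2-(prop-2-en-1-yl)-5-[(triethylsilyl)oxy]heptanoate | C=CC[C@@](C)(C(=O)OC)[C@H](O)C[C@H](O[Si](CC)(CC)CC)C(C)C | intermediate
12 | methyl (2R,3R,5S)-3-[(tert-butyldimethylsilyl)oxy]-2,6-dimethyl-2-(prop-2-en-1-yl)-5-[(triethylsilyl)oxy]heptanoate | C=CC[C@@](C)(C(=O)OC)[C@H](O[Si](C)(C)C(C)(C)C)C[C@H](O[Si](CC)(CC)CC)C(C)C | intermediate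
13 | methyl (2R,3R,5S)-3-[(tert-butyldimethylsilyl)oxy]-2,6-dimethyl-2-(2-oxoethyl)-5-[(triethylsilyl)oxy]heptanoate | O=CC[C@@](C)(C(=O)OC)[C@H](O[Si](C)(C)C(C)(C)C)C[C@H](O[Si](CC)(CC)CC)C(C)C | intermediate (not isolated)
14 | dimethyl (2R)-2-{(1R,3S)-1-[(tert-butyldimethylsilyl)oxy]-4-methyl-3-[(triethylsilyl)oxy]pentyl}-2-methylbutanedioate | COC(=O)C[C@@](C)(C(=O)OC)[C@H](O[Si](C)(C)C(C)(C)C)C[C@H](O[Si](CC)(CC)CC)C(C)C | intermediate
15 | lithium enolate of 14 at C5 | COC(O[Li])=C[C@@](C)(C(=O)OC)[C@H](O[Si](C)(C)C(C)(C)C)C[C@H](O[Si](CC)(CC)CC)C(C)C | intermediate (not isolated)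
16 | C5-trifluoroacetyl derivative of 14 (C5 epimers) | COC(=O)C(C(=O)C(F)(F)F)[C@@](C)(C(=O)OC)[C@H](O[Si](C)(C)C(C)(C)C)C[C@H](O[Si](CC)(CC)CC)C(C)C | intermediate (not isolated)
17 | dimethyl (2R)-2-{(1R,3S)-1-[(tert-butyldimethylsilyl)oxy]-4-methyl-3-[(triethylsilyl)oxy]pentyl}-3-diazo-2-methylbutanedioate (precursor of the key step) | COC(=O)C(=[N+]=[N-])[C@@](C)(C(=O)OC)[C@H](O[Si](C)(C)C(C)(C)C)C[C@H](O[Si](CC)(CC)CC)C(C)C | intermediate
18 | rhodium carbenoid at C5 (the Rh atom stands for the Rh2(OAc)4 unit) | COC(=O)C(=[Rh])[C@@](C)(C(=O)OC)[C@H](O[Si](C)(C)C(C)(C)C)C[C@H](O[Si](CC)(CC)CC)C(C)C | intermediate (not isolated)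
19 | dimethyl (1R,2S,3S,5R)-5-[(tert-butyldimethylsilyl)oxy]-1-methyl-3-(propan-2-yl)-3-[(triethylsilyl)oxy]cyclopentane-1,2-dicarboxylate (product of the key step) | COC(=O)[C@@H]1[C@@](O[Si](CC)(CC)CC)(C(C)C)C[C@@H](O[Si](C)(C)C(C)(C)C)[C@]1(C)C(=O)OC | intermediate
20 | methyl (1R,2S,3S,5R)-5-[(tert-butyldimethylsilyl)oxy]-2-formyl-1-methyl-3-(propan-2-yl)-3-[(triethylsilyl)oxy]cyclopentane-1-carboxylate | O=C[C@@H]1[C@@](O[Si](CC)(CC)CC)(C(C)C)C[C@@H](O[Si](C)(C)C(C)(C)C)[C@]1(C)C(=O)OC | intermediate
21 | (2-methylprop-2-en-1-yl)magnesium chloride | CC(=C)C[Mg]Cl | starting material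
22 | B-(2-methylprop-2-en-1-yl)diisopinocampheylborane of the (−)-α-pinene series | C[C@@H]1[C@H](C[C@H]2C[C@@H]1C2(C)C)B(CC(C)=C)[C@H]3C[C@H]4C[C@@H]([C@@H]3C)C4(C)C | intermediate (not isolated)
23 | methyl (1R,2R,3S,5R)-5-[(tert-butyldimethylsilyl)oxy]-2-[(1R)-1-hydroxy-3-methylbut-3-en-1-yl]-1-methyl-3-(propan-2-yl)-3-[(triethylsilyl)oxy]cyclopentane-1-carboxylate | CC(=C)C[C@@H](O)[C@@H]1[C@@](O[Si](CC)(CC)CC)(C(C)C)C[C@@H](O[Si](C)(C)C(C)(C)C)[C@]1(C)C(=O)OC | intermediate (not isolated)
24 | (3R,3aR,4S,6R,6aR)-6-[(tert-butyldimethylsilyl)oxy]-6a-methyl-3-(2-methylprop-2-en-1-yl)-4-(propan-2-yl)-4-[(triethylsilyl)oxy]hexahydro-1H-cyclopenta[c]furan-1-one | CC(=C)C[C@H]1OC(=O)[C@@]2(C)[C@H](O[Si](C)(C)C(C)(C)C)C[C@](O[Si](CC)(CC)CC)(C(C)C)[C@@H]12 | intermediate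
25 | (3R,3aR,4S,6R,6aR)-6-[(tert-butyldimethylsilyl)oxy]-6a-methyl-3-(2-methylprop-2-en-1-yl)-4-(propan-2-yl)-4-[(triethylsilyl)oxy]hexahydro-1H-cyclopenta[c]furan-1-ol (both epimers at C1 of the lactol) | CC(=C)C[C@H]1OC(O)[C@@]2(C)[C@H](O[Si](C)(C)C(C)(C)C)C[C@](O[Si](CC)(CC)CC)(C(C)C)[C@@H]12 | intermediate
26 | ethenylmagnesium bromide | C=C[Mg]Br | starting material
27 | bromomagnesium alkoxide of the ring-opened hydroxy aldehyde form of 25 | O=C[C@@]1(C)[C@H](O[Si](C)(C)C(C)(C)C)C[C@](O[Si](CC)(CC)CC)(C(C)C)[C@H]1[C@H](O[Mg]Br)CC(C)=C | intermediate (not isolated)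
28 | (1R)-1-{(1S,2R,3S,5R)-5-[(tert-butyldimethylsilyl)oxy]-2-[(1R)-1-hydroxy-3-methylbut-3-en-1-yl]-1-methyl-3-(propan-2-yl)-3-[(triethylsilyl)oxy]cyclopentyl}prop-2-en-1-ol | C=C[C@@H](O)[C@@]1(C)[C@H](O[Si](C)(C)C(C)(C)C)C[C@](O[Si](CC)(CC)CC)(C(C)C)[C@H]1[C@H](O)CC(C)=C | intermediate
29 | (1S,2R,4S,5R,6R,10R)-2-[(tert-butyldimethylsilyl)oxy]-1,8-dimethyl-4-(propan-2-yl)-4-[(triethylsilyl)oxy]bicyclo[5.3.0]dec-8-ene-6,10-diol (target numbering) | O[C@@H]1CC(C)=C[C@@H](O)[C@@]2(C)[C@H](O[Si](C)(C)C(C)(C)C)C[C@](O[Si](CC)(CC)CC)(C(C)C)[C@@H]12 | intermediate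
30 | angelic acid, (2Z)-2-methylbut-2-enoic acid | C/C=C(/C)C(=O)O | starting material
31 | (2Z)-2-methylbut-2-enoic 2,4,6-trichlorobenzoic anhydride | C/C=C(/C)C(=O)OC(=O)c1c(Cl)cc(Cl)cc1Cl | intermediate (not isolated)
32 | (1S,2R,4S,5R,6R,10R)-2-[(tert-butyldimethylsilyl)oxy]-1,8-dimethyl-4-(propan-2-yl)-4-[(triethylsilyl)oxy]bicyclo[5.3.0]dec-8-ene-6,10-diyl bis[(2Z)-2-methylbut-2-enoate] (target numbering) | C/C=C(/C)C(=O)O[C@@H]1CC(C)=C[C@@H](OC(=O)/C(C)=C\C)[C@@]2(C)[C@H](O[Si](C)(C)C(C)(C)C)C[C@](O[Si](CC)(CC)CC)(C(C)C)[C@@H]12 | intermediate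
33 | (1R,2R,4S,5R,6R,10R)-2,4-dihydroxy-1,8-dimethyl-4-(propan-2-yl)bicyclo[5.3.0]dec-8-ene-6,10-diyl bis[(2Z)-2-methylbut-2-enoate] (target numbering), CNP0249167.1 | C/C=C(/C)C(=O)O[C@@H]1CC(C)=C[C@@H](OC(=O)/C(C)=C\C)[C@@]2(C)[C@H](O)C[C@](O)(C(C)C)[C@@H]12 | target

## Step count and least certain steps

Total step count: 17. Longest linear sequence: 17 steps (1 → 33); compounds 5, 9, 21, 26 and 30 are bought.

**Step 10 (key step).** The carbenoid 18 carries only one ester and is highly electrophilic, so the likeliest failure is diversion before insertion: hydride abstraction from C4 without C–C bond formation, migration of a C1 substituent onto the carbenoid carbon, attack on the C4 silyl ether oxygen to give an oxonium ylide, or carbenoid dimerisation. The C4–H bond is also shielded by the isopropyl and triethylsilyl groups. The C6 ester may come out on the isopropyl side, and base equilibration would then risk β-elimination of the C4 silyloxy group. Fallback: the same C4–C5 bond is made by a polar addition, so the C4 configuration is set in the ring closure and not transferred. Setting out from 14, its lithium enolate 15 is brominated with N-bromosuccinimide to the C5-bromo diester F1. The triethylsilyl ether alone is cleaved with pyridinium p-toluenesulfonate in MeOH to the C4 alcohol F2, which Dess–Martin periodinane oxidises to the C4 ketone F3. SmI2 (divalent samarium) in THF at −78 °C then forms the C5 samarium enolate, which adds to the C4 ketone in an intramolecular Reformatsky reaction to the cyclopentanol F4; samarium bridges the ketone and ester oxygens, so the C4 hydroxyl and the C6 ester should come out cis. Et3SiOTf and 2,6-lutidine return to 19.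

**Step 9.** The likeliest failure is slow or O-selective trifluoroacetylation of the enolate 15, whose nucleophilic carbon is next to the quaternary C1, followed by incomplete deacylative transfer at the crowded C5. Fallback: the diazo group is built from a C5 ketone. Setting out from 14, hydroxylation of its potassium enolate (KN(SiMe3)2, THF, −78 °C) with 2-(benzenesulfonyl)-3-phenyloxaziridine gives the C5-hydroxy diester F5. Dess–Martin oxidation gives the α-keto ester F6, condensation with p-toluenesulfonyl hydrazide gives the hydrazone F7, and Et3N in CH2Cl2 eliminates sulfinate (Bamford–Stevens reaction) to return to 17.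

**Step 11.** The likeliest failure is over-reduction: the aluminium hemiacetal collapses before the quench, the aldehyde is reduced on to the C6 alkoxide, and this closes onto the C10 ester to a lactone at the wrong oxidation level. Attack at the C10 ester is less likely. Fallback: setting out from 19, Me(MeO)NH·HCl and iPrMgCl convert the less hindered C6 ester into the N-methoxy-N-methylamide F8. Its chelated tetrahedral intermediate with iBu2AlH cannot be reduced further and gives 20 on work-up.

**Step 12.** The likeliest failure is poor facial selectivity, with the bias of the crowded aldehyde 20 overriding the reagent, or sluggish addition of the bulky borane 22. Fallback: C6 is corrected by inversion. Setting out from 20, the Grignard reagent 21 is added directly (THF, −78 °C). If the substrate-preferred adduct is the C6 epimer of the hydroxy ester F9, it closes to the epimeric lactone F10. LiOH opens this to the hydroxy acid F11, and a Mitsunobu lactonisation (PPh3, diisopropyl azodicarboxylate) closes the ring with inversion at C6 and returns to 24.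

**Step 14.** The likeliest failure is poor facial selectivity at C10, if the magnesium chelate is not formed or if the C1 methyl group blocks the outer face. Fallback: C10 is set by reduction. Setting out from 25, the C10 epimer of the diol F12 (alone or mixed with 28) is carried through the metathesis to the epimeric bicyclic diol F13. MnO2 oxidises only the allylic C10 alcohol, to the enone F14. A Corey–Bakshi–Shibata reduction with the (S)-2-methyl-oxazaborolidine and catecholborane, in which the quaternary C1 side acts as the large group, should then give the 10R alcohol and return to 29.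

## Further compounds

F1 | step 10 | C5-bromo derivative of 14 (C5 epimers) | COC(=O)C(Br)[C@@](C)(C(=O)OC)[C@H](O[Si](C)(C)C(C)(C)C)C[C@H](O[Si](CC)(CC)CC)C(C)C
F2 | step 10 | C4 alcohol from F1 (triethylsilyl group removed) | COC(=O)C(Br)[C@@](C)(C(=O)OC)[C@H](O[Si](C)(C)C(C)(C)C)C[C@H](O)C(C)C
F3 | step 10 | C4 ketone from F2 | COC(=O)C(Br)[C@@](C)(C(=O)OC)[C@H](O[Si](C)(C)C(C)(C)C)CC(=O)C(C)C
F4 | step 10 | dimethyl (1R,2S,3S,5R)-5-[(tert-butyldimethylsilyl)oxy]-3-hydroxy-1-methyl-3-(propan-2-yl)cyclopentane-1,2-dicarboxylate | COC(=O)[C@@H]1[C@@](O)(C(C)C)C[C@@H](O[Si](C)(C)C(C)(C)C)[C@]1(C)C(=O)OC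
F5 | step 9 | C5-hydroxy derivative of 14 (C5 epimers) | COC(=O)C(O)[C@@](C)(C(=O)OC)[C@H](O[Si](C)(C)C(C)(C)C)C[C@H](O[Si](CC)(CC)CC)C(C)C
F6 | step 9 | C5-oxo derivative of 14 (α-keto ester) | COC(=O)C(=O)[C@@](C)(C(=O)OC)[C@H](O[Si](C)(C)C(C)(C)C)C[C@H](O[Si](CC)(CC)CC)C(C)C
F7 | step 9 | p-toluenesulfonylhydrazone of F6 at C5 | COC(=O)C(=NNS(=O)(=O)c1ccc(C)cc1)[C@@](C)(C(=O)OC)[C@H](O[Si](C)(C)C(C)(C)C)C[C@H](O[Si](CC)(CC)CC)C(C)C
F8 | step 11 | N-methoxy-N-methylamide of 19 at C6 | CON(C)C(=O)[C@@H]1[C@@](O[Si](CC)(CC)CC)(C(C)C)C[C@@H](O[Si](C)(C)C(C)(C)C)[C@]1(C)C(=O)OC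
F9 | step 12 | C6 epimer of hydroxy ester 23 | CC(=C)C[C@H](O)[C@@H]1[C@@](O[Si](CC)(CC)CC)(C(C)C)C[C@@H](O[Si](C)(C)C(C)(C)C)[C@]1(C)C(=O)OC
F10 | step 12 | C6 epimer of lactone 24 | CC(=C)C[C@@H]1OC(=O)[C@@]2(C)[C@H](O[Si](C)(C)C(C)(C)C)C[C@](O[Si](CC)(CC)CC)(C(C)C)[C@@H]12
F11 | step 12 | hydroxy acid from F10 (free C10 carboxylic acid, C6 epimeric alcohol) | CC(=C)C[C@H](O)[C@@H]1[C@@](O[Si](CC)(CC)CC)(C(C)C)C[C@@H](O[Si](C)(C)C(C)(C)C)[C@]1(C)C(=O)O
F12 | step 14 | C10 epimer of diol 28 | C=C[C@H](O)[C@@]1(C)[C@H](O[Si](C)(C)C(C)(C)C)C[C@](O[Si](CC)(CC)CC)(C(C)C)[C@H]1[C@H](O)CC(C)=C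
F13 | step 14 | C10 epimer of bicyclic diol 29 | O[C@@H]1CC(C)=C[C@H](O)[C@@]2(C)[C@H](O[Si](C)(C)C(C)(C)C)C[C@](O[Si](CC)(CC)CC)(C(C)C)[C@@H]12
F14 | step 14 | C10 ketone of 29 (cycloheptenone with free C6 hydroxyl) | O[C@@H]1CC(C)=CC(=O)[C@@]2(C)[C@H](O[Si](C)(C)C(C)(C)C)C[C@](O[Si](CC)(CC)CC)(C(C)C)[C@@H]12
A1 | alternative 1 | cis-fused bicyclo[5.3.0]dec-8-en-6-one with C10 p-methoxybenzyl ether, C2 tert-butyldimethylsilyl ether and C4 secondary triethylsilyl ether | O=C1CC(C)=C[C@@H](OCc3ccc(OC)cc3)[C@@]2(C)[C@H](O[Si](C)(C)C(C)(C)C)C[C@H](O[Si](CC)(CC)CC)[C@@H]12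
A2 | alternative 2 | bicyclic cycloheptadiene with methyl ester at C8, C8=C9 and C5=C6 double bonds, C6 silyl enol ether, C10 and C2 silyl ethers and C4 as CH-isopropyl | CC(C)(C)[Si](C)(C)OC=1CC(C(=O)OC)=C[C@@H](O[Si](C)(C)C(C)(C)C)[C@@]2(C)[C@H](O[Si](C(C)C)(C(C)C)C(C)C)C[C@H](C(C)C)C=12
A3 | alternative 3 | cis-bicyclo[5.3.0]decane-6,10-dione with saturated methyl-bearing C8, C2 silyl ether and free C4 tertiary alcohol | O=C1C[C@@H](C)CC(=O)[C@@]2(C)[C@H](O[Si](C)(C)C(C)(C)C)C[C@](O)(C(C)C)[C@@H]12
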